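The plan takes ring D (the dihydrofuran) apart at both bonds to its lone stereocentre: C2 is bonded to the ring oxygen O1 and to benzylic C3, so cutting O1–C2 and C2–C3 leaves a one-carbon piece and a ring C phenol with an ortho exocyclic CH2. In one operation a formal [4+1] annulation joins an ortho-quinone methide, released from a sulfone, to a chiral cinchona ammonium ylide of tert-butyl acetate, which forms both bonds, closes ring D and sets (S)-C2. The precursor is 3-bromo-5-(methoxymethoxy)-2-(tosylmethyl)phenol; its bromine later links ring C to a separately built 7-geranylbenzofuran (rings A and B) by Negishi coupling.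

Key step: step 6

Ring and atom labels: rings A and B are the benzene and furan rings of the benzofuran, ring C is the benzene ring of the dihydrobenzofuran, ring D is its dihydrofuran ring (O1, C2, C3). "Geranyl" means (2E)-3,7-dimethylocta-2,6-dien-1-yl.

The ammonium group, quinine- or quinidine-derived, is the one that a trial shows to deliver (S)-C2.

Design notes:
- The para oxygen of the sulfone precursor is masked as a methoxymethyl (MOM) ether and not a silyl ether. MOM is inert to carbonate and phenoxide and cannot migrate. It is also the group that directs metalation on ring A, so one acid step unmasks both phenols at the end.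
- The ammonium salt is made beforehand, so that no free alkyl bromide meets the phenoxide in the key step.
- The ester is turned into the carbinol before the coupling, so that C2 no longer carries an acidic hydrogen.

Step 1
Reactants: 1 5-bromoresorcinol
Product: 3 2-bromo-4,6-dihydroxybenzaldehyde, via aryl iminium chloride 2 (not isolated)
Conditions: POCl3, DMF, MeCN, 0 °C to rt; then H2O, 50 °C
Reagents that add atoms: N,N-dimethylformamide, CN(C)C=O; water, O
Why: Vilsmeier–Haack formylation: the chloroiminium ion should attack C4 of the resorcinol, the position para to one hydroxyl and ortho to the other that 5-substituted resorcinols normally use, and warming with water hydrolyses iminium salt 2 to the aldehyde.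

Step 2
Reactants: 3 2-bromo-4,6-dihydroxybenzaldehyde
Product: 4 2-bromo-6-hydroxy-4-(methoxymethoxy)benzaldehyde
Conditions: MOMCl (1.05 equiv), iPr2NEt, CH2Cl2, 0 °C
Reagents that add atoms: chloromethyl methyl ether, COCCl
Why: Base-mediated O-alkylation (Williamson type): the hydroxyl para to the aldehyde is the more acidic and is free, whereas the ortho hydroxyl is held in a hydrogen bond to the carbonyl, so one equivalent of MOMCl should go to the para oxygen.

Step 3
Reactants: 4 2-bromo-6-hydroxy-4-(methoxymethoxy)benzaldehyde
Product: 5 3-bromo-2-(hydroxymethyl)-5-(methoxymethoxy)phenol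
Conditions: NaBH4, MeOH/THF, 0 °C; NH4Cl work-up
Reagents that add atoms: none
Why: Borohydride reduction of an aldehyde to the primary alcohol, which leaves the aryl bromide and the acetal untouched, with a buffered work-up so that the electron-rich benzylic alcohol is not ionised.

Step 4
Reactants: 5 3-bromo-2-(hydroxymethyl)-5-(methoxymethoxy)phenol
Product: 6 3-bromo-5-(methoxymethoxy)-2-[(4-methylbenzenesulfonyl)methyl]phenol
Conditions: p-TolSO2H (1.5 equiv, freshly liberated from p-TolSO2Na), CH2Cl2, rt
Reagents that add atoms: p-toluenesulfinic acid, Cc1ccc(cc1)S(=O)O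
Why: Acid-promoted SN1-type alkylation of a sulfinate at sulfur: the benzylic alcohol, activated by the ortho hydroxyl and the para alkoxy group, ionises under the weakly acidic sulfinic acid and is captured to give the sulfone, under conditions mild enough to spare the MOM acetal.

Step 5
Reactants: 7 quinine or quinidine; 8 tert-butyl bromoacetate
Product: 9 1-(2-tert-butoxy-2-oxoethyl)quinin-1-ium or -quinidin-1-ium bromide (alkylated at the quinuclidine nitrogen)
Conditions: THF, rt; salt collected by filtration
Reagents that add atoms: none
Why: Menshutkin quaternisation: the quinuclidine nitrogen is far more nucleophilic than the quinoline nitrogen or the hydroxyl, so the primary bromide should alkylate it cleanly.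

Step 6
Reactants: 6 3-bromo-5-(methoxymethoxy)-2-[(4-methylbenzenesulfonyl)methyl]phenol; 9 1-(2-tert-butoxy-2-oxoethyl)quinin-1-ium or -quinidin-1-ium bromide
Product: 12 tert-butyl (S)-4-bromo-6-(methoxymethoxy)-2,3-dihydro-1-benzofuran-2-carboxylate, via ortho-quinone methide 10 (not isolated), via phenoxide ammonium betaine 11 (not isolated)
Conditions: 9 (1.3 equiv, appropriate pseudoenantiomer), Cs2CO3 (3 equiv), CH2Cl2, 0 °C to rt; alkaloid recovered by acid extraction
Reagents that add atoms: none
Why: Proposed new method: Cs2CO3 deprotonates phenol 6, which expels p-toluenesulfinate to give ortho-quinone methide 10, and it converts salt 9 into its ester-stabilised ammonium ylide; the ylide carbon adds in a 1,4 sense to the unsubstituted methide CH2 (new C2–C3 bond) and the phenoxide of betaine 11 then displaces the alkaloid at the ammonium-bearing carbon (new O1–C2 bond). The closest known reaction type is the formal [4+1] annulation of cinchona ammonium or sulfonium ylides with ortho-quinone methides that bear a substituent on the methide carbon, so enantiocontrol at C2 with a bare CH2 terminus is the untested element. Ring D closes by a 5-exo-tet SN2 displacement with inversion at C2. C2, the only new stereocentre, is controlled by the chosen ammonium group, which is the leaving group and therefore still bonded to C2 when its configuration is fixed: the C2–H of 11 lies between N+ and the ester and is acidic, so the two epimers of 11 should interconvert by deprotonation and the faster-closing (R)-epimer should be drained to (S)-12. The step needs enantioselectivity, which rests on that chiral ammonium group, and capture of 10 by the ylide ahead of its self-condensation, which the para methoxymethoxy donor, the flanking bromine and reversible re-addition of sulfinate should secure. Making salt 9 beforehand keeps free alkyl bromide away from the phenoxide, and the ester C2–H of 12 is too weakly acidic for Cs2CO3 in CH2Cl2 to erase the result.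

Step 7
Reactants: 12 tert-butyl (S)-4-bromo-6-(methoxymethoxy)-2,3-dihydro-1-benzofuran-2-carboxylate
Product: 14 (S)-2-[4-bromo-6-(methoxymethoxy)-2,3-dihydro-1-benzofuran-2-yl]propan-2-ol, via methyl ketone 13 (not isolated)
Conditions: MeMgBr (4 equiv), CeCl3 (anhydrous), THF, −78 °C to rt
Reagents that add atoms: methylmagnesium bromide, C[Mg]Br
Why: Double Grignard addition to an ester through ketone 13: the organocerium species formed from MeMgBr and CeCl3 is weakly basic, so addition should outrun enolisation at C2 and the (S) configuration is kept, while the aryl bromide and the acetal are inert.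

Step 8
Reactants: 15 benzofuran-6-ol
Product: 16 6-(methoxymethoxy)-1-benzofuran
Conditions: MOMCl, iPr2NEt, CH2Cl2, 0 °C to rt
Reagents that add atoms: chloromethyl methyl ether, COCCl
Why: Base-mediated O-alkylation of the phenol, giving a MOM ether that protects the oxygen and serves as the directing group for the next step.

Step 9
Reactants: 16 6-(methoxymethoxy)-1-benzofuran; 17 geranyl bromide
Product: 19 {7-[(2E)-3,7-dimethylocta-2,6-dien-1-yl]-6-(methoxymethoxy)-1-benzofuran-2-yl}trimethylsilane, via 2-silylbenzofuran 18 (not isolated)
Conditions: n-BuLi, THF, −78 °C, then TMSCl, to 0 °C; s-BuLi, TMEDA, −78 °C; CuI (0.5 equiv), 17, −78 °C to 0 °C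
Reagents that add atoms: chlorotrimethylsilane, C[Si](C)(C)Cl
Why: Sequential deprotonative metalations: n-BuLi removes the most acidic proton (the furan C2–H) and TMSCl caps that site in the flask, after which directed ortho-metalation by s-BuLi/TMEDA should occur at C7, the position flanked by the MOM ether and the ring oxygen, and copper-mediated SN2 allylation of the aryl anion with 17 attaches the chain at its primary carbon with the E double bond unchanged.

Step 10
Reactants: 19 {7-[(2E)-3,7-dimethylocta-2,6-dien-1-yl]-6-(methoxymethoxy)-1-benzofuran-2-yl}trimethylsilane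
Product: 20 7-[(2E)-3,7-dimethylocta-2,6-dien-1-yl]-6-(methoxymethoxy)-1-benzofuran
Conditions: Bu4NF, THF, 0 °C to rt
Reagents that add atoms: none
Why: Fluoride-induced protodesilylation of a 2-silyl heteroarene, whose C(sp2)–Si bond next to the ring oxygen is cleaved readily while the MOM ether and the alkenes are inert to Bu4NF.

Step 11
Reactants: 20 7-[(2E)-3,7-dimethylocta-2,6-dien-1-yl]-6-(methoxymethoxy)-1-benzofuran; 14 (S)-2-[4-bromo-6-(methoxymethoxy)-2,3-dihydro-1-benzofuran-2-yl]propan-2-ol
Product: 22 (S)-2-{4-[7-geranyl-6-(methoxymethoxy)-1-benzofuran-2-yl]-6-(methoxymethoxy)-2,3-dihydro-1-benzofuran-2-yl}propan-2-ol, via benzofuran-2-ylzinc chloride 21 (not isolated)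
Conditions: 20 (1.6 equiv), n-BuLi, THF, −78 °C; ZnCl2, to rt; then 14, Pd(OAc)2 (3 mol %), SPhos, THF, 50 °C
Reagents that add atoms: none
Why: Negishi cross-coupling: the furan C2–H of 20 is its most acidic proton, transmetalation to zinc gives a reagent mild enough to tolerate the free tertiary alcohol and the acetals, and coupling with aryl bromide 14 forms the bond between rings B and C without touching the stereocentre.

Step 12
Reactants: 22 (S)-2-{4-[7-geranyl-6-(methoxymethoxy)-1-benzofuran-2-yl]-6-(methoxymethoxy)-2,3-dihydro-1-benzofuran-2-yl}propan-2-ol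
Product: 23 (S)-4-{7-[(2E)-3,7-dimethylocta-2,6-dien-1-yl]-6-hydroxy-1-benzofuran-2-yl}-2-(2-hydroxypropan-2-yl)-2,3-dihydro-1-benzofuran-6-ol (target)
Conditions: HCl (1 M), MeOH/THF, rt to 40 °C
Reagents that add atoms: none
Why: Acid-catalysed acetal methanolysis: dilute HCl in methanol should cleave both aryl MOM ethers (the formaldehyde unit leaves as dimethoxymethane) at a temperature at which the tertiary alcohol, the geranyl alkenes and the stereocentre are expected to survive.

Compound list

1 | 5-bromoresorcinol | Oc1cc(O)cc(Br)c1 | starting material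
2 | (2-bromo-4,6-dihydroxybenzylidene)dimethylammonium chloride | C[N+](C)=Cc1c(O)cc(O)cc1Br.[Cl-] | intermediate
3 | 2-bromo-4,6-dihydroxybenzaldehyde | O=Cc1c(O)cc(O)cc1Br | intermediate
4 | 2-bromo-6-hydroxy-4-(methoxymethoxy)benzaldehyde | O=Cc1c(O)cc(OCOC)cc1Br | intermediate
5 | 3-bromo-2-(hydroxymethyl)-5-(methoxymethoxy)phenol | OCc1c(O)cc(OCOC)cc1Br | intermediate
6 | 3-bromo-5-(methoxymethoxy)-2-[(4-methylbenzenesulfonyl)methyl]phenol | Cc1ccc(cc1)S(=O)(=O)Cc1c(O)cc(OCOC)cc1Br | intermediate
7 | quinine or quinidine (alkaloid configuration not encoded in the SMILES of 7, 9 and 11) | C=CC1CN2CCC1CC2C(c3ccnc4ccc(OC)cc34)O | starting material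
8 | tert-butyl bromoacetate | CC(C)(C)OC(=O)CBr | starting material
9 | 1-(2-tert-butoxy-2-oxoethyl)quinin-1-ium or -quinidin-1-ium bromide | C=CC1C[N+]2(CC(=O)OC(C)(C)C)CCC1CC2C(c3ccnc4ccc(OC)cc34)O.[Br-] | intermediate
10 | 5-bromo-3-(methoxymethoxy)-6-methylidenecyclohexa-2,4-dien-1-one (ortho-quinone methide) | C=C1C(=O)C=C(OCOC)C=C1Br | intermediate
11 | 3-bromo-2-[(2R)-3-tert-butoxy-3-oxo-2-(quinin- or quinidin-1-ium-1-yl)propyl]-5-(methoxymethoxy)phenolate (productive epimer shown) | C=CC1C[N+]2([C@H](Cc3c([O-])cc(OCOC)cc3Br)C(=O)OC(C)(C)C)CCC1CC2C(c4ccnc5ccc(OC)cc45)O | intermediate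
12 | tert-butyl (S)-4-bromo-6-(methoxymethoxy)-2,3-dihydro-1-benzofuran-2-carboxylate | Brc1cc(OCOC)cc2c1C[C@@H](C(=O)OC(C)(C)C)O2 | intermediate
13 | 1-[(S)-4-bromo-6-(methoxymethoxy)-2,3-dihydro-1-benzofuran-2-yl]ethan-1-one | Brc1cc(OCOC)cc2c1C[C@@H](C(C)=O)O2 | intermediate
14 | (S)-2-[4-bromo-6-(methoxymethoxy)-2,3-dihydro-1-benzofuran-2-yl]propan-2-ol | Brc1cc(OCOC)cc2c1C[C@@H](C(C)(C)O)O2 | intermediate
15 | benzofuran-6-ol | Oc1ccc2ccoc2c1 | starting material
16 | 6-(methoxymethoxy)-1-benzofuran | COCOc1ccc2ccoc2c1 | intermediate
17 | geranyl bromide | CC(C)=CCC/C(C)=C/CBr | starting material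
18 | [6-(methoxymethoxy)-1-benzofuran-2-yl]trimethylsilane | COCOc1ccc2cc([Si](C)(C)C)oc2c1 | intermediate
19 | {7-[(2E)-3,7-dimethylocta-2,6-dien-1-yl]-6-(methoxymethoxy)-1-benzofuran-2-yl}trimethylsilane | CC(C)=CCC/C(C)=C/Cc1c(OCOC)ccc2cc([Si](C)(C)C)oc12 | intermediate
20 | 7-[(2E)-3,7-dimethylocta-2,6-dien-1-yl]-6-(methoxymethoxy)-1-benzofuran | CC(C)=CCC/C(C)=C/Cc1c(OCOC)ccc2ccoc12 | intermediate
21 | {7-[(2E)-3,7-dimethylocta-2,6-dien-1-yl]-6-(methoxymethoxy)-1-benzofuran-2-yl}zinc chloride | CC(C)=CCC/C(C)=C/Cc1c(OCOC)ccc2cc([Zn]Cl)oc12 | intermediate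
22 | (S)-2-{4-[7-geranyl-6-(methoxymethoxy)-1-benzofuran-2-yl]-6-(methoxymethoxy)-2,3-dihydro-1-benzofuran-2-yl}propan-2-ol | CC(C)=CCC/C(C)=C/Cc1c(OCOC)ccc2cc(-c3cc(OCOC)cc4c3C[C@@H](C(C)(C)O)O4)oc12 | intermediate
23 | (S)-4-{7-[(2E)-3,7-dimethylocta-2,6-dien-1-yl]-6-hydroxy-1-benzofuran-2-yl}-2-(2-hydroxypropan-2-yl)-2,3-dihydro-1-benzofuran-6-ol | CC(C)=CCC/C(C)=C/Cc1c(O)ccc2cc(-c3cc(O)cc4c3C[C@@H](C(C)(C)O)O4)oc12 | target

Total steps: 12. Longest linear sequence: 8 steps (steps 1, 2, 3, 4, 6, 7, 11 and 12).

Steps most likely to fail

Step 6 (key step). What may go wrong: weak discrimination between the two betaine epimers by the ammonium group (low enantiomeric purity at C2), self-condensation of the bare methide before the ylide captures it, or loss of the amine from the betaine by elimination instead of ring closure. The fallback uses known chemistry, sets out from 6, returns at 14 and makes steps 5 to 7 unnecessary. Sulfone 6 would be treated with 2-methylprop-1-enylmagnesium bromide (2.5 equiv, THF, −78 °C to 0 °C), which releases the same methide and adds to it in a 1,4 sense to give 3-bromo-5-(methoxymethoxy)-2-(3-methylbut-2-en-1-yl)phenol F1. Acetylation (Ac2O, pyridine) should give the aryl acetate F2. Shi epoxidation (D-fructose-derived ketone, KHSO5, K2CO3 buffer, MeCN/dimethoxymethane/H2O, 0 °C) is expected to give the (R)-epoxide F3. K2CO3 in MeOH would then remove the acetate, and the phenoxide should open the epoxide at its secondary carbon (5-exo-tet, inversion) to give 14 with the (S) configuration.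

Step 9. What may go wrong: incomplete capping of the furan C2 position before the second metalation, metalation at C5 or at the acetal CH2 in place of C7, or allylic transposition (attack through the tertiary carbon) during the alkylation. The fallback sets out from 15, returns at 20 and makes steps 8 to 10 unnecessary; it replaces C–H metalation by halogenation and halogen–metal exchange. Electrophilic iodination of phenol 15 at the position flanked by both oxygens (I2, morpholine, CH2Cl2, rt) should give 7-iodo-1-benzofuran-6-ol F4. MOMCl and iPr2NEt would give 7-iodo-6-(methoxymethoxy)-1-benzofuran F5. Iodine–magnesium exchange (iPrMgCl·LiCl, THF, −20 °C) should give [6-(methoxymethoxy)-1-benzofuran-7-yl]magnesium chloride F6 without touching the furan C2–H. CuI-catalysed allylation of F6 with 17 should then give 20.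

Step 12. What may go wrong: acid-promoted cyclisation of the geranyl chain onto the neighbouring phenol (chroman formation), addition of methanol to the alkenes, or dehydration of the tertiary alcohol, each competing with acetal cleavage. The fallback sets out from 22 and returns at 23 and uses no Brønsted acid. TMSOTf with 2,2′-bipyridyl (CH2Cl2, 0 °C) should exchange the aryl MOM ethers for silyl ethers and silylate the tertiary alcohol, giving the tris(trimethylsilyl) ether F7. K2CO3 in MeOH at rt would then remove the three silyl groups to give 23.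

Further compounds

F1 | step 6 | 3-bromo-5-(methoxymethoxy)-2-(3-methylbut-2-en-1-yl)phenol | CC(C)=CCc1c(O)cc(OCOC)cc1Br
F2 | step 6 | 3-bromo-5-(methoxymethoxy)-2-(3-methylbut-2-en-1-yl)phenyl acetate | CC(C)=CCc1c(OC(C)=O)cc(OCOC)cc1Br
F3 | step 6 | 3-bromo-2-{[(2R)-3,3-dimethyloxiran-2-yl]methyl}-5-(methoxymethoxy)phenyl acetate | CC1(C)O[C@@H]1Cc2c(OC(C)=O)cc(OCOC)cc2Br
F4 | step 9 | 7-iodo-1-benzofuran-6-ol | Oc1ccc2ccoc2c1I
F5 | step 9 | 7-iodo-6-(methoxymethoxy)-1-benzofuran | COCOc1ccc2ccoc2c1I
F6 | step 9 | [6-(methoxymethoxy)-1-benzofuran-7-yl]magnesium chloride | COCOc1ccc2ccoc2c1[Mg]Cl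
F7 | step 12 | tris(trimethylsilyl) ether of 23 (both phenols and the tertiary alcohol silylated) | CC(C)=CCC/C(C)=C/Cc1c(O[Si](C)(C)C)ccc2cc(-c3cc(O[Si](C)(C)C)cc4c3C[C@@H](C(C)(C)O[Si](C)(C)C)O4)oc12
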